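**Retrosynthetic overview**
- The target is the SEM-deprotected form of a dienone whose two C–prenyl bonds at the quaternary ring carbon are both cut back to aryl 1,1-dimethylallyl ethers (two consecutive Claisen [3,3] shifts, the second one dearomative).
- The bis(ether) phenol is cut at the ring–carbinol bond into a magnesium phenolate and an (S)-α-alkoxy aldehyde; chelation control sets the carbinol centre from the bought one.
- The phenol comes from phloroglucinol by Friedel–Crafts acylation and palladium-catalysed O-tert-prenylation; the aldehyde comes from L-valine-derived methyl (S)-2-hydroxy-3-methylbutanoate.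
- No ring is formed: the only ring is bought as phloroglucinol and dearomatised in the second Claisen shift.

Assumption: the target is one enol tautomer of a rapidly equilibrating 2-acylcyclohexane-1,3,5-trione and is drawn as in the given SMILES; tert-butyl (2-methylbut-3-en-2-yl) carbonate is treated as a purchasable reagent.

**Route**

Step 1
Reactants: 1 methyl (2S)-2-hydroxy-3-methylbutanoate
Product: 2 methyl (2S)-3-methyl-2-{[2-(trimethylsilyl)ethoxy]methoxy}butanoate
Conditions: SEMCl, i-Pr2NEt, n-Bu4NI (cat.), CH2Cl2, 0 °C → rt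
Reagents that add atoms: 2-(trimethylsilyl)ethoxymethyl chloride (SEMCl), ClCOCC[Si](C)(C)C
Why: O-alkylation of the secondary alcohol with a chloromethyl ether under amine base does not enolise the ester, so the bought (S) centre is kept, and the SEM acetal can later chelate magnesium and be removed without hydrogenation or protic acid.

Step 2
Reactants: 2 methyl (2S)-3-methyl-2-{[2-(trimethylsilyl)ethoxy]methoxy}butanoate
Product: 3 (2S)-3-methyl-2-{[2-(trimethylsilyl)ethoxy]methoxy}butanal
Conditions: i-Bu2AlH (1.1 equiv), CH2Cl2, −78 °C; then aq. KNaC4H4O6 (potassium sodium tartrate); used at once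
Reagents that add atoms: none
Why: Partial ester reduction with i-Bu2AlH stops at the aldehyde because the α-alkoxy-chelated aluminium hemiacetal survives at −78 °C until work-up, and the α centre is not touched.

Step 3
Reactants: 4 phloroglucinol (benzene-1,3,5-triol)
Product: 5 2-methyl-1-(2,4,6-trihydroxyphenyl)propan-1-one
Conditions: i-PrCOCl (1.05 equiv), AlCl3 (4 equiv), CH2Cl2/PhNO2, 0 → 40 °C; then ice/aq. HCl
Reagents that add atoms: isobutyryl chloride, CC(C)C(Cl)=O
Why: Friedel–Crafts acylation of the very electron-rich ring stops after one acyl group because the hydrogen-bonded aryl ketone deactivates the ring.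

Step 4
Reactants: 5 2-methyl-1-(2,4,6-trihydroxyphenyl)propan-1-one
Product: 6 1-{2-hydroxy-4,6-bis[(2-methylbut-3-en-2-yl)oxy]phenyl}-2-methylpropan-1-one
Conditions: tert-butyl (2-methylbut-3-en-2-yl) carbonate (2.2 equiv), Pd(PPh3)4 (5 mol %), THF, 0 °C; isolated and stored cold
Reagents that add atoms: tert-butyl (2-methylbut-3-en-2-yl) carbonate, CC(C)(C)OC(=O)OC(C)(C)C=C
Why: In this Tsuji–Trost-type O-allylation the phenoxide attacks the more substituted end of the 1,1-dimethyl-π-allylpalladium cation at low temperature, giving tertiary ethers at the para hydroxyl and at one of the two equivalent ortho hydroxyls while the last hydroxyl stays locked in its hydrogen bond to the ketone.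

Step 5
Reactants: 6 1-{2-hydroxy-4,6-bis[(2-methylbut-3-en-2-yl)oxy]phenyl}-2-methylpropan-1-one; 3 (2S)-3-methyl-2-{[2-(trimethylsilyl)ethoxy]methoxy}butanal
Product: 8 1-{2-hydroxy-3-[(1S,2S)-1-hydroxy-3-methyl-2-{[2-(trimethylsilyl)ethoxy]methoxy}butyl]-4,6-bis[(2-methylbut-3-en-2-yl)oxy]phenyl}-2-methylpropan-1-one, via bromomagnesium phenolate 7 (not isolated)
Conditions: EtMgBr (1.0 equiv), Et2O, 0 °C; solvent exchange to CH2Cl2; 3 (1.2 equiv), −20 °C → rt; then H2O
Reagents that add atoms: none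
Why: In this Casiraghi-type ortho-specific hydroxyalkylation the magnesium on the phenolate oxygen chelates the aldehyde C=O and the α-OSEM oxygen (Cram chelate) and delivers the aldehyde only to the free ortho carbon, which attacks the face opposite the isopropyl group, so the new carbinol centre is (S), syn to the bought (S) centre.

Step 6
Reactants: 8 1-{2-hydroxy-3-[(1S,2S)-1-hydroxy-3-methyl-2-{[2-(trimethylsilyl)ethoxy]methoxy}butyl]-4,6-bis[(2-methylbut-3-en-2-yl)oxy]phenyl}-2-methylpropan-1-one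
Product: 10 3,5-dihydroxy-4-[(1S,2S)-1-hydroxy-3-methyl-2-{[2-(trimethylsilyl)ethoxy]methoxy}butyl]-6,6-bis(3-methylbut-2-en-1-yl)-2-(2-methylpropanoyl)cyclohexa-2,4-dien-1-one, via monoprenyl phenol 9 (not isolated)
Conditions: degassed PhMe, 110 °C, sealed tube
Reagents that add atoms: none
Why: Two consecutive aromatic Claisen rearrangements ([3,3]-sigmatropic) turn each 1,1-dimethylallyl ether into a C-prenyl group: the first goes to the only free ortho carbon and rearomatises to 9, the second goes to the same carbon in a dearomative shift driven by formation of the enolised β-triketone; the quaternary carbon carries two identical groups and the side-chain stereocentres are not involved.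

Step 7
Reactants: 10 3,5-dihydroxy-4-[(1S,2S)-1-hydroxy-3-methyl-2-{[2-(trimethylsilyl)ethoxy]methoxy}butyl]-6,6-bis(3-methylbut-2-en-1-yl)-2-(2-methylpropanoyl)cyclohexa-2,4-dien-1-one
Product: 11 3,5-dihydroxy-4-[(1S,2S)-1,2-dihydroxy-3-methylbutyl]-6,6-bis(3-methylbut-2-en-1-yl)-2-(2-methylpropanoyl)cyclohexa-2,4-dien-1-one (CNP0123430.1)
Conditions: MgBr2·OEt2 (10 equiv), MeNO2, Et2O, rt, under argon; then H2O
Reagents that add atoms: none
Why: Chelation-assisted Lewis-acid cleavage of the SEM acetal (bromide attacks silicon, ethene and formaldehyde are lost) needs no protic acid, oxidant or hydrogen, so the prenyl groups, the carbinol next to the enol and both stereocentres are left alone.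

**Compound list**

1 | methyl (2S)-2-hydroxy-3-methylbutanoate | CC(C)[C@H](O)C(=O)OC | starting material
2 | methyl (2S)-3-methyl-2-{[2-(trimethylsilyl)ethoxy]methoxy}butanoate | CC(C)[C@H](OCOCC[Si](C)(C)C)C(=O)OC | intermediate
3 | (2S)-3-methyl-2-{[2-(trimethylsilyl)ethoxy]methoxy}butanal | CC(C)[C@H](OCOCC[Si](C)(C)C)C=O | intermediate
4 | phloroglucinol (benzene-1,3,5-triol) | Oc1cc(O)cc(O)c1 | starting material
5 | 2-methyl-1-(2,4,6-trihydroxyphenyl)propan-1-one | CC(C)C(=O)c1c(O)cc(O)cc1O | intermediate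
6 | 1-{2-hydroxy-4,6-bis[(2-methylbut-3-en-2-yl)oxy]phenyl}-2-methylpropan-1-one | CC(C)C(=O)c1c(O)cc(OC(C)(C)C=C)cc1OC(C)(C)C=C | intermediate
7 | bromomagnesium 2-(2-methylpropanoyl)-3,5-bis[(2-methylbut-3-en-2-yl)oxy]phenolate (not isolated) | CC(C)C(=O)c1c(O[Mg]Br)cc(OC(C)(C)C=C)cc1OC(C)(C)C=C | intermediate
8 | 1-{2-hydroxy-3-[(1S,2S)-1-hydroxy-3-methyl-2-{[2-(trimethylsilyl)ethoxy]methoxy}butyl]-4,6-bis[(2-methylbut-3-en-2-yl)oxy]phenyl}-2-methylpropan-1-one | CC(C)C(=O)c1c(OC(C)(C)C=C)cc(OC(C)(C)C=C)c([C@H](O)[C@@H](OCOCC[Si](C)(C)C)C(C)C)c1O | intermediate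
9 | 1-{2,4-dihydroxy-3-[(1S,2S)-1-hydroxy-3-methyl-2-{[2-(trimethylsilyl)ethoxy]methoxy}butyl]-5-(3-methylbut-2-en-1-yl)-6-[(2-methylbut-3-en-2-yl)oxy]phenyl}-2-methylpropan-1-one (not isolated) | CC(C)C(=O)c1c(OC(C)(C)C=C)c(CC=C(C)C)c(O)c([C@H](O)[C@@H](OCOCC[Si](C)(C)C)C(C)C)c1O | intermediate
10 | 3,5-dihydroxy-4-[(1S,2S)-1-hydroxy-3-methyl-2-{[2-(trimethylsilyl)ethoxy]methoxy}butyl]-6,6-bis(3-methylbut-2-en-1-yl)-2-(2-methylpropanoyl)cyclohexa-2,4-dien-1-one | CC(C)=CCC1(CC=C(C)C)C(=O)C(C(=O)C(C)C)=C(O)C([C@H](O)[C@@H](OCOCC[Si](C)(C)C)C(C)C)=C1O | intermediate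
11 | 3,5-dihydroxy-4-[(1S,2S)-1,2-dihydroxy-3-methylbutyl]-6,6-bis(3-methylbut-2-en-1-yl)-2-(2-methylpropanoyl)cyclohexa-2,4-dien-1-one | CC(C)=CCC1(CC=C(C)C)C(=O)C(C(=O)C(C)C)=C(O)C([C@H](O)[C@@H](O)C(C)C)=C1O | target

**Step count**

Total steps: 7. Longest linear sequence: 5 steps (steps 1, 2, 5, 6, 7 from 1; the branch from 4 through steps 3, 4, 5, 6, 7 is equally long).

**Steps most likely to fail, with fallbacks**

Step 5 (magnesium-templated hydroxyalkylation). The phenolate 7 is chelated by its own ketone and flanked by a bulky tertiary ether, and the tertiary allyl ethers may not tolerate the magnesium salts. The fallback sets out from 5 and comes back at 8; it forms the C–C bond before the ethers are made. 5 is deprotonated with EtMgBr (3 equiv, Et2O then CH2Cl2) to tris(bromomagnesium) 2-(2-methylpropanoyl)benzene-1,3,5-triolate F1. F1 adds to 3 at an unhindered carbon between two O–Mg groups under the same chelate model and gives, after aqueous work-up, 1-{2,4,6-trihydroxy-3-[(1S,2S)-1-hydroxy-3-methyl-2-{[2-(trimethylsilyl)ethoxy]methoxy}butyl]phenyl}-2-methylpropan-1-one F2. Pd(PPh3)4 and tert-butyl (2-methylbut-3-en-2-yl) carbonate (2.2 equiv, THF, 0 °C) then etherify the para hydroxyl and the ortho hydroxyl remote from the side chain. The third hydroxyl is hydrogen-bonded and flanked by two substituents, so it stays free, and the product is 8.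

Step 6 (double Claisen). The second shift could go to the side-chain-bearing carbon instead, and the free ortho-hydroxybenzylic alcohol could lose water to a quinone methide at 110 °C. The fallback sets out from 8 and comes back at 10. The phenol and the benzylic hydroxyl are tied together with t-Bu2Si(OTf)2 and 2,6-lutidine (CH2Cl2, 0 °C) as the di-tert-butylsilylene derivative of 8 F3. This blocks the quinone methide path and makes the side-chain carbon more hindered. Heating F3 in toluene gives, through the silylene-protected monoprenyl phenol F4 (not isolated), the di-tert-butylsilylene derivative of 10 F5. HF·pyridine in THF at 0 °C removes the silylene and returns 10.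

Step 7 (SEM removal on the dearomatised product). The hindered secondary SEM ether may resist MgBr2·OEt2 or fluoride, or the product may not survive them. The fallback sets out from 1 and comes back at 11; it removes the protecting group before any alkene is present, so that the Claisen step gives the target directly.
- 1 is benzylated with benzyl 2,2,2-trichloroacetimidate and catalytic TfOH to methyl (2S)-2-(benzyloxy)-3-methylbutanoate F6.
- F6 is reduced with i-Bu2AlH at −78 °C to (2S)-2-(benzyloxy)-3-methylbutanal F7.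
- 5 is converted as above into tris(bromomagnesium) 2-(2-methylpropanoyl)benzene-1,3,5-triolate F1, which adds to F7 under chelation control to give 1-{3-[(1S,2S)-2-(benzyloxy)-1-hydroxy-3-methylbutyl]-2,4,6-trihydroxyphenyl}-2-methylpropan-1-one F8.
- Hydrogenolysis (H2, Pd/C, EtOAc, rt, stopped at full debenzylation) gives 1-{3-[(1S,2S)-1,2-dihydroxy-3-methylbutyl]-2,4,6-trihydroxyphenyl}-2-methylpropan-1-one F9.
- Pd(PPh3)4 and the carbonate etherify the two less hindered phenols to 1-{3-[(1S,2S)-1,2-dihydroxy-3-methylbutyl]-2-hydroxy-4,6-bis[(2-methylbut-3-en-2-yl)oxy]phenyl}-2-methylpropan-1-one F10.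
- Heating F10 in toluene gives, through the monoprenyl phenol 1-{3-[(1S,2S)-1,2-dihydroxy-3-methylbutyl]-2,4-dihydroxy-5-(3-methylbut-2-en-1-yl)-6-[(2-methylbut-3-en-2-yl)oxy]phenyl}-2-methylpropan-1-one F11 (not isolated), the target 11.

**Further compounds**

F1 | step 5 | tris(bromomagnesium) 2-(2-methylpropanoyl)benzene-1,3,5-triolate | CC(C)C(=O)c1c(O[Mg]Br)cc(O[Mg]Br)cc1O[Mg]Br
F2 | step 5 | 1-{2,4,6-trihydroxy-3-[(1S,2S)-1-hydroxy-3-methyl-2-{[2-(trimethylsilyl)ethoxy]methoxy}butyl]phenyl}-2-methylpropan-1-one | CC(C)C(=O)c1c(O)cc(O)c([C@H](O)[C@@H](OCOCC[Si](C)(C)C)C(C)C)c1O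
F3 | step 6 | di-tert-butylsilylene derivative of 8 (silicon bridges the phenol oxygen and the benzylic oxygen; 1-{(4S)-2,2-di-tert-butyl-4-[(1S)-2-methyl-1-{[2-(trimethylsilyl)ethoxy]methoxy}propyl]-5,7-bis[(2-methylbut-3-en-2-yl)oxy]-4H-1,3,2-benzodioxasilin-8-yl}-2-methylpropan-1-one) | CC(C)C(=O)c1c(OC(C)(C)C=C)cc(OC(C)(C)C=C)c2c1O[Si](C(C)(C)C)(C(C)(C)C)O[C@@H]2[C@@H](OCOCC[Si](C)(C)C)C(C)C
F4 | step 6 | silylene-protected monoprenyl phenol (F3 after the first Claisen shift: one ether replaced by a free hydroxyl and a prenyl group on the adjacent ring carbon) | CC(C)C(=O)c1c(OC(C)(C)C=C)c(CC=C(C)C)c(O)c2c1O[Si](C(C)(C)C)(C(C)(C)C)O[C@@H]2[C@@H](OCOCC[Si](C)(C)C)C(C)C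
F5 | step 6 | di-tert-butylsilylene derivative of 10 (silicon bridges the enol oxygen next to the acyl-bearing carbon and the carbinol oxygen) | CC(C)=CCC1(CC=C(C)C)C(=O)C(C(=O)C(C)C)=C2O[Si](C(C)(C)C)(C(C)(C)C)O[C@H]([C@@H](OCOCC[Si](C)(C)C)C(C)C)C2=C1O
F6 | step 7 | methyl (2S)-2-(benzyloxy)-3-methylbutanoate | CC(C)[C@H](OCc1ccccc1)C(=O)OC
F7 | step 7 | (2S)-2-(benzyloxy)-3-methylbutanal | CC(C)[C@H](OCc1ccccc1)C=O
F8 | step 7 | 1-{3-[(1S,2S)-2-(benzyloxy)-1-hydroxy-3-methylbutyl]-2,4,6-trihydroxyphenyl}-2-methylpropan-1-one | CC(C)C(=O)c1c(O)cc(O)c([C@H](O)[C@@H](OCc2ccccc2)C(C)C)c1O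
F9 | step 7 | 1-{3-[(1S,2S)-1,2-dihydroxy-3-methylbutyl]-2,4,6-trihydroxyphenyl}-2-methylpropan-1-one | CC(C)C(=O)c1c(O)cc(O)c([C@H](O)[C@@H](O)C(C)C)c1O
F10 | step 7 | 1-{3-[(1S,2S)-1,2-dihydroxy-3-methylbutyl]-2-hydroxy-4,6-bis[(2-methylbut-3-en-2-yl)oxy]phenyl}-2-methylpropan-1-one | CC(C)C(=O)c1c(OC(C)(C)C=C)cc(OC(C)(C)C=C)c([C@H](O)[C@@H](O)C(C)C)c1O
F11 | step 7 | 1-{3-[(1S,2S)-1,2-dihydroxy-3-methylbutyl]-2,4-dihydroxy-5-(3-methylbut-2-en-1-yl)-6-[(2-methylbut-3-en-2-yl)oxy]phenyl}-2-methylpropan-1-one | CC(C)C(=O)c1c(OC(C)(C)C=C)c(CC=C(C)C)c(O)c([C@H](O)[C@@H](O)C(C)C)c1O
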